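The earlier runs and the new flask come from a simulation with constants of no real substance, noise included.

Slowness was what I read first in gamma: the over-reaction product took until 12.0 h to reach 8%, and stood at 51% at 25.0 h, while the target read 52% and 47% at those two times.

common to all: solid substrate 0.30 M; gas 27 mM (held)
- theta: second substrate 0.50 equiv; free catalyst 0.087 mol%; temperature −5 °C; run made earlier
- delta: second substrate 0.50 equiv; free catalyst 0.24 mol%; temperature 17 °C; run made earlier
- gamma: second substrate 0.50 equiv; free catalyst 0.6 mol%; temperature −5 °C; run made earlier
- north: second substrate 0.500 equiv; free catalyst 0.12 mol%; at 25 °C throughout; time 25 h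
- south: second substrate 0.500 equiv; free catalyst 0.5 mol%; at 25 °C until 1.5 h, from then on at −15 °C; time 8.0 h

| run | time / h | target / % | over-reaction product / % | solid substrate / % |
|---|---|---|---|---|
| theta | 4.00 | 3 | 0 | 57 |
| theta | 12.0 | 7 | 1 | 39 |
| theta | 20.0 | 7 | 0 | 33 |
| theta | 25.0 | 17 | 0 | 27 |
| delta | 1.00 | 2 | 0 | 86 |
| delta | 2.50 | 5 | 3 | 68 |
| delta | 3.00 | 6 | 3 | 65 |
| delta | 5.00 | 20 | 0 | 47 |
| delta | 6.00 | 22 | 4 | 39 |
| gamma | 2.00 | 2 | 1 | 73 |
| gamma | 4.00 | 6 | 1 | 57 |
| gamma | 6.00 | 19 | 5 | 44 |
| gamma | 12.0 | 52 | 8 | 7 |
| gamma | 25.0 | 47 | 51 | 0 |

(each reading ± 2 percentage points)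

- as a solid, counted per litre of solution: solid substrate
- at the start none of the solid substrate is in solution
- at the start none of the gas is in solution
- what has only dissolved of solid substrate counts as not reacted

* which of the two ends with the higher share of target in all that became target or over-reaction product ("neither" if they lie within 2 percentage points) (north / south / neither)
* share of target in all that became target or over-reaction product, north
* share of target in all that became target or over-reaction product, south

I treated the loss of target at the held gas as pseudo-first-order. I called λ the fraction of the target lost to over-reaction per hour, and read it in gamma between those two readings, taking the mean of the two target values as the level although no reading showed the course between them, as 0.0668 h⁻¹. I assumed λ scaled with the catalyst loading, and let the exposure E be λ times the mean age of the target, so that the asked share came out as exp(−E). For steady build-up I put that mean age at half of the time.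

But gamma was cold. The delta run, at 17 °C, showed 4% over-reaction product beside 22% target at 6.00 h. Taking its mean target as half of that last value gave λ = 0.0606 h⁻¹, which was 2.27 times gamma's value scaled to delta's loading. Carrying that factor exponentially in temperature, I got 0.0408 h⁻¹ for north, so E = 0.510 and a share of 60.0%.

The objection was that this factor hung on an over-reaction reading of 4% with a scatter of 2 percentage points. One scatter upward multiplied that reading by 1.50, and carried to north the same way it gave a share of 41.2%, so I kept that as my low end.

South's warm start worried me too, but delta had 2% target at 1.00 h, far less than at 6.00 h, so I reckoned south at its cold λ of 0.0384 h⁻¹. That gave E = 0.154 and a share of 85.7%.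

The forecast also chose south, with 90% for south and, above my figure, 80% for north, holding that “Over-reaction follows target build-up and takes off once substrate is depleted”.

The flasks gave south: 38.3% for north and 93.8% for south.

    coupling partner + free catalyst + target → free catalyst + over-reaction product (k = 2.68 M⁻² s⁻¹, Ea = 42.0 kJ mol⁻¹)
    starting material + free catalyst ⇌ catalyst intermediate A (K = 8.15 M⁻¹, k = 0.302 M⁻¹ s⁻¹, Ea = 35.0 kJ mol⁻¹, ΔH = −52.0 kJ mol⁻¹)
    solid substrate ⇌ starting material, rate k3*(cs3 - [starting material]) while solid is left; crystals form when [starting material] > cs3 (solubility = 0.180 M, k = 8.21 × 10⁻⁵ s⁻¹)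
    gas ⇌ coupling partner, rate k4*(csat - [coupling partner]) (kL = 0.00448 s⁻¹)
    second substrate + free catalyst ⇌ catalyst intermediate B (K = 24.6 M⁻¹, k = 1.47 M⁻¹ s⁻¹, Ea = 51.0 kJ mol⁻¹, ΔH = −35.0 kJ mol⁻¹)
    coupling partner + catalyst intermediate A → free catalyst + target (k = 2.35 M⁻¹ s⁻¹, Ea = 37.0 kJ mol⁻¹)
    coupling partner + catalyst intermediate B → free catalyst + second product (k = 1.29 M⁻¹ s⁻¹, Ea = 44.0 kJ mol⁻¹)
    (constants at 25 °C)

In north, target stood at 44.7% and over-reaction product at 13.1% at 12.5 h; by 25.0 h they stood at 37.2% and 59.8%, a λ of 0.0913 h⁻¹, higher than the 0.0408 h⁻¹ I had built from 0.0668 h⁻¹. In south, 23.7% target and 1.56% over-reaction product stood at 8.00 h, an E of 0.0639. Scaled by loading, that E gave 85.8% for south's neighbour at 1.2 mol% of free catalyst, whose simulated share was 81.0%.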